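**Retrosynthetic overview**
1. The butenolide arm is cut at C12–C13: cross-metathesis of a C-9 allyl group with α-methylene-γ-butyrolactone, then an exo-to-endo double-bond shift; the C-8 methylene comes from a C-8 ketone.
2. Ring B comes from a cis-hydrindanone by a one-carbon ring expansion: LiCHBr2 adds to the C-8 ketone and C-10 shifts from C-8 to the new carbon C-9; the enolate this leaves is allylated at C-9.
3. The angular methyl comes from enolate methylation; ring A is closed at C3–C4 by ester-enolate alkylation after an enantioselective Mukaiyama–Michael addition (C4–C5).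
4. The cyclopentenone is made by a Pauson–Khand reaction of 5-chloropent-1-yne, ethylene and CO.
5. Ring order: five-membered ring, then ring A, then expansion of the five-membered ring to ring B, then the lactone.

Assumption: the SMILES is taken literally; it describes a cis-fused decalin (H-5 and the C-10 methyl on the same face), and labdane numbering (C-1 to C-20) is used for positions.

**Step 1**
Reactants: 1 5-chloropent-1-yne
Product: 2 2-(3-chloropropyl)cyclopent-2-en-1-one
Conditions: Co2(CO)8 (5 mol%), ethylene (40 bar), CO (60 bar), toluene, 130 °C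
Reagents that add atoms: ethylene C=C; carbon monoxide [C-]#[O+]
Why: Intermolecular Pauson–Khand reaction; the alkyne substituent ends up next to the carbonyl, so only the 2-substituted enone forms, and no stereocenter is made.

**Step 2**
Reactants: 3 methyl propanoate
Product: 5 tert-butyl[(1-methoxyprop-1-en-1-yl)oxy]dimethylsilane (E/Z mixture), via lithium enolate 4 (not isolated)
Conditions: LiN(i-Pr)2, THF, −78 °C; TBSCl, DMPU, −78 → 23 °C; distillation
Reagents that add atoms: tert-butyldimethylsilyl chloride CC(C)(C)[Si](C)(C)Cl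
Why: Kinetic ester enolization and O-silylation (Ireland-type silyl ketene acetal formation); the E/Z ratio does not matter because C-4 is enolized again in step 3.

**Step 3**
Reactants: 2 2-(3-chloropropyl)cyclopent-2-en-1-one; 5 tert-butyl[(1-methoxyprop-1-en-1-yl)oxy]dimethylsilane
Product: 8 methyl (3aR,4R)-1-{[tert-butyl(dimethyl)silyl]oxy}-4-methyl-3,3a,4,5,6,7-hexahydro-2H-indene-4-carboxylate, via Michael adduct 6 (not isolated), via ester enolate 7 (not isolated)
Conditions: BINOL-derived imidodiphosphorimidate (IDPi) acid (2 mol%, enantiomer chosen for the required C-5 configuration), toluene, −60 °C; then LiN(i-Pr)2 (1.3 equiv), THF–DMPU, −78 → 23 °C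
Reagents that add atoms: none
Why: Proposed new method: the acid is silylated by 5 to a silylium/IDPi ion pair that O-silylates enone 2, and the confined chiral counteranion shields one face so that 5 adds at C-5 to give (S)-adduct 6 as its TBS enol ether; LiN(i-Pr)2 then forms ester enolate 7, which closes ring A by 6-exo-tet alkylation through the conformer in which H-5 eclipses the enolate double bond (A(1,3) strain), placing CO2Me cis to H-5 whatever the enolate geometry; the closest known reactions are IDPi- and oxazaborolidinium-catalysed Mukaiyama–Michael additions to enoates and unsubstituted cyclic enones, not shown for an α-alkylcyclopentenone or with an in-flask enolate ring closure.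

**Step 4**
Reactants: 8 methyl (3aR,4R)-1-{[tert-butyl(dimethyl)silyl]oxy}-4-methyl-3,3a,4,5,6,7-hexahydro-2H-indene-4-carboxylate
Product: 10 methyl (3aR,4R,7aR)-4,7a-dimethyl-1-oxooctahydro-1H-indene-4-carboxylate, via sulfonium enolate 9 (not isolated)
Conditions: tris(dimethylamino)sulfonium difluorotrimethylsilicate (TASF), MeI, THF, −78 → 0 °C
Reagents that add atoms: iodomethane CI
Why: Fluoride cleavage of the silyl enol ether gives the regiodefined enolate (Noyori–Kuwajima alkylation), and MeI attacks C-10 on the H-5 face because the other face is blocked by the axial C-4 methyl, giving the cis-hydrindanone.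

**Step 5**
Reactants: 10 methyl (3aR,4R,7aR)-4,7a-dimethyl-1-oxooctahydro-1H-indene-4-carboxylate; 11 3-bromoprop-1-ene (allyl bromide)
Product: 14 methyl (1R,4aR,5S,8aR)-1,4a-dimethyl-6-oxo-5-(prop-2-en-1-yl)decahydronaphthalene-1-carboxylate, via dibromomethyl alkoxide 12 (not isolated), via ring-expanded enolate 13 (not isolated)
Conditions: CH2Br2, lithium 2,2,6,6-tetramethylpiperidide, THF, −78 °C; n-BuLi, −95 → 0 °C; then 11, HMPA, −78 → 0 °C
Reagents that add atoms: dibromomethane BrCBr
Why: Nozaki–Yamamoto β-oxido carbenoid ring expansion: after Br/Li exchange the more substituted carbon C-10 shifts from C-8 to the carbenoid carbon with retention (a non-pericyclic 1,2-shift), giving the six-membered ring B as its C-8/C-9 lithium enolate only; allyl bromide then attacks C-9 on the convex face, anti to the pseudo-axial C-10–C-1 bond, so the allyl group is cis to the angular methyl.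

**Step 6**
Reactants: 14 methyl (1R,4aR,5S,8aR)-1,4a-dimethyl-6-oxo-5-(prop-2-en-1-yl)decahydronaphthalene-1-carboxylate
Product: 15 methyl (1R,4aS,5R,8aR)-1,4a-dimethyl-6-methylidene-5-(prop-2-en-1-yl)decahydronaphthalene-1-carboxylate
Conditions: Zn, CH2Br2, TiCl4, THF–CH2Cl2, 0 → 23 °C
Reagents that add atoms: dibromomethane BrCBr
Why: Lombardo methylenation is non-basic, so the hindered, epimerizable C-8 ketone becomes the exocyclic methylene without loss of the C-9 configuration and without touching the ester.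

**Step 7**
Reactants: 15 methyl (1R,4aS,5R,8aR)-1,4a-dimethyl-6-methylidene-5-(prop-2-en-1-yl)decahydronaphthalene-1-carboxylate
Product: 17 [(1R,4aS,5R,8aR)-1,4a-dimethyl-6-methylidene-5-(prop-2-en-1-yl)decahydronaphthalen-1-yl]methyl acetate, via primary alcohol 16 (not isolated)
Conditions: LiAlH4, THF, 0 → 23 °C; then pyridine, Ac2O, DMAP, 0 → 23 °C
Reagents that add atoms: acetic anhydride CC(=O)OC(C)=O
Why: Hydride reduction of the neopentyl ester to the alkoxide, then DMAP-catalysed acetylation in the same flask; no stereocenter is affected.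

**Step 8**
Reactants: 17 [(1R,4aS,5R,8aR)-1,4a-dimethyl-6-methylidene-5-(prop-2-en-1-yl)decahydronaphthalen-1-yl]methyl acetate; 18 3-methylideneoxolan-2-one (α-methylene-γ-butyrolactone)
Product: 19 [(1R,4aS,5R,8aR)-1,4a-dimethyl-6-methylidene-5-[(2E)-2-(2-oxooxolan-3-ylidene)ethyl]decahydronaphthalen-1-yl]methyl acetate
Conditions: 18 (3 equiv), second-generation Hoveyda–Grubbs catalyst (5 mol%), 2,6-dichloro-1,4-benzoquinone (10 mol%), CH2Cl2, 40 °C
Reagents that add atoms: none
Why: Olefin cross-metathesis: only the monosubstituted allyl alkene reacts, the hindered 1,1-disubstituted C-8 methylene is inert, and the quinone suppresses Ru–H isomerization; the alkene geometry is lost in step 9.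

**Step 9**
Reactants: 19 [(1R,4aS,5R,8aR)-1,4a-dimethyl-6-methylidene-5-[(2E)-2-(2-oxooxolan-3-ylidene)ethyl]decahydronaphthalen-1-yl]methyl acetate
Product: 20 [(1R,4aS,5R,8aR)-1,4a-dimethyl-6-methylidene-5-[2-(2-oxo-2,5-dihydrofuran-3-yl)ethyl]decahydronaphthalen-1-yl]methyl acetate
Conditions: RuHCl(CO)(PPh3)3 (5 mol%), toluene, 60 °C
Reagents that add atoms: none
Why: Metal-hydride addition/β-hydride elimination moves the conjugated exocyclic C12=C13 bond into the lactone ring (C13=C14), the more stable butenolide; the electron-poor alkylidene lactone should insert Ru–H faster than the hindered C-8 methylene.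

**Compound list**
1 | 5-chloropent-1-yne | ClCCCC#C | starting material
2 | 2-(3-chloropropyl)cyclopent-2-en-1-one | O=C1CCC=C1CCCCl | intermediate
3 | methyl propanoate | CCC(=O)OC | starting material
4 | lithium 1-methoxyprop-1-en-1-olate (lithium enolate of 3; not isolated) | CC=C(OC)O[Li] | intermediate
5 | tert-butyl[(1-methoxyprop-1-en-1-yl)oxy]dimethylsilane (E/Z mixture) | CC=C(OC)O[Si](C)(C)C(C)(C)C | intermediate
6 | methyl (2RS)-2-[(1S)-3-{[tert-butyl(dimethyl)silyl]oxy}-2-(3-chloropropyl)cyclopent-2-en-1-yl]propanoate (Michael adduct; not isolated) | CC(C)(C)[Si](C)(C)OC1=C(CCCCl)[C@@H](CC1)C(C)C(=O)OC | intermediate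
7 | lithium ester enolate of 6 (not isolated) | CC(C)(C)[Si](C)(C)OC1=C(CCCCl)[C@@H](CC1)C(C)=C(OC)O[Li] | intermediate
8 | methyl (3aR,4R)-1-{[tert-butyl(dimethyl)silyl]oxy}-4-methyl-3,3a,4,5,6,7-hexahydro-2H-indene-4-carboxylate | CC(C)(C)[Si](C)(C)OC1CC[C@H]2[C@](C)(C(=O)OC)CCCC=12 | intermediate
9 | tris(dimethylamino)sulfonium (3aR,4R)-4-(methoxycarbonyl)-4-methyl-3,3a,4,5,6,7-hexahydro-2H-inden-1-olate (not isolated) | [O-]C1CC[C@H]2[C@](C)(C(=O)OC)CCCC=12.CN(C)[S+](N(C)C)N(C)C | intermediate
10 | methyl (3aR,4R,7aR)-4,7a-dimethyl-1-oxooctahydro-1H-indene-4-carboxylate | O=C1CC[C@H]2[C@](C)(C(=O)OC)CCC[C@]21C | intermediate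
11 | 3-bromoprop-1-ene (allyl bromide) | C=CCBr | starting material
12 | lithium (3aR,4R,7aR)-1-(dibromomethyl)-4-(methoxycarbonyl)-4,7a-dimethyloctahydro-1H-inden-1-olate (both C-1 epimers; not isolated) | [Li]OC1(C(Br)Br)CC[C@H]2[C@](C)(C(=O)OC)CCC[C@]21C | intermediate
13 | lithium (4aR,5R,8aR)-5-(methoxycarbonyl)-5,8a-dimethyl-3,4,4a,5,6,7,8,8a-octahydronaphthalen-2-olate (not isolated) | [Li]OC1CC[C@H]2[C@](C)(C(=O)OC)CCC[C@@]2(C)C=1 | intermediate
14 | methyl (1R,4aR,5S,8aR)-1,4a-dimethyl-6-oxo-5-(prop-2-en-1-yl)decahydronaphthalene-1-carboxylate | O=C1CC[C@H]2[C@](C)(C(=O)OC)CCC[C@@]2(C)[C@@H]1CC=C | intermediate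
15 | methyl (1R,4aS,5R,8aR)-1,4a-dimethyl-6-methylidene-5-(prop-2-en-1-yl)decahydronaphthalene-1-carboxylate | C=C1CC[C@H]2[C@](C)(C(=O)OC)CCC[C@@]2(C)[C@@H]1CC=C | intermediate
16 | [(1R,4aS,5R,8aR)-1,4a-dimethyl-6-methylidene-5-(prop-2-en-1-yl)decahydronaphthalen-1-yl]methanol (as its aluminate; not isolated) | C=C1CC[C@H]2[C@](C)(CO)CCC[C@@]2(C)[C@@H]1CC=C | intermediate
17 | [(1R,4aS,5R,8aR)-1,4a-dimethyl-6-methylidene-5-(prop-2-en-1-yl)decahydronaphthalen-1-yl]methyl acetate | C=C1CC[C@H]2[C@](C)(COC(C)=O)CCC[C@@]2(C)[C@@H]1CC=C | intermediate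
18 | 3-methylideneoxolan-2-one (α-methylene-γ-butyrolactone) | C=C1CCOC1=O | starting material
19 | [(1R,4aS,5R,8aR)-1,4a-dimethyl-6-methylidene-5-[(2E)-2-(2-oxooxolan-3-ylidene)ethyl]decahydronaphthalen-1-yl]methyl acetate | C=C1CC[C@H]2[C@](C)(COC(C)=O)CCC[C@@]2(C)[C@@H]1C/C=C3/C(=O)OCC3 | intermediate
20 | [(1R,4aS,5R,8aR)-1,4a-dimethyl-6-methylidene-5-[2-(2-oxo-2,5-dihydrofuran-3-yl)ethyl]decahydronaphthalen-1-yl]methyl acetate (CNP0350004.1; labdane numbering 4R,5R,9R,10S) | C=C1CC[C@H]2[C@](C)(COC(C)=O)CCC[C@@]2(C)[C@@H]1CCC1=CCOC1=O | target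

**Totals**
Total steps: 9. Longest linear sequence: 8 (steps 1 and 3 to 9; step 2 is a one-step side branch).

**Steps most likely to fail**

Step 3 (the new reaction). The α-alkyl enone may react slowly or with low enantioselectivity. Fallback, from 2 and 5, back at 10: run the Mukaiyama–Michael addition with an achiral silyl Lewis acid (TBSOTf or HNTf2, a known reaction class). This gives the racemic adduct, that is 6 together with the mirror-image adduct F1. LiN(i-Pr)2 as in step 3 carries it through the mirror-image ester enolate F2 to the racemic bicyclic enol ether, 8 plus the mirror-image bicyclic enol ether F3. TASF/MeI as in step 4 gives, through the mirror-image sulfonium enolate F4, the racemic keto ester, 10 plus the mirror-image keto ester F5. The enantiomers are separated by preparative HPLC on a chiral stationary phase, and 10 goes on to step 5.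

Step 5. LiCHBr2 may add poorly to the hindered ketone, or C-7 may migrate instead of C-10. Fallback, from 10, back at enolate 13: add LiCH(SPh)2 (from bis(phenylsulfanyl)methane and n-BuLi) to 10 to give the β-hydroxy dithioacetal F6. Treat it with CuOTf (monovalent copper triflate) and i-Pr2NEt in benzene at 78 °C; thionium-ion formation drives the cationic semipinacol shift of C-10 (Cohen ring expansion) to the α-phenylsulfanyl decalone F7. Reductive C–S cleavage with lithium 4,4'-di-tert-butylbiphenylide at −78 °C gives enolate 13, which is allylated with 11 as in step 5 to 14.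

Step 9. The Ru–H catalyst may also move the C-8 exocyclic double bond into the ring. Fallback, from 14, back at 20: reduce 14 with LiAlH4 to the diol F8. Acetylate the primary hydroxyl selectively (AcCl, 2,4,6-collidine, CH2Cl2, −78 °C) to the hydroxy acetate F9, and oxidize with Dess–Martin periodinane to the keto acetate F10. Cross-metathesis with 18 as in step 8 gives the keto alkylidene lactone F11. Isomerize it with RhCl3·3H2O in ethanol at 70 °C, where no other alkene is present, to the keto butenolide F12. Lombardo methylenation as in step 6 gives 20.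

**Further compounds**
F1 | step 3 | mirror-image Michael adduct (enantiomer of 6) | CC(C)(C)[Si](C)(C)OC1=C(CCCCl)[C@H](CC1)C(C)C(=O)OC
F2 | step 3 | mirror-image ester enolate (enantiomer of 7) | CC(C)(C)[Si](C)(C)OC1=C(CCCCl)[C@H](CC1)C(C)=C(OC)O[Li]
F3 | step 3 | mirror-image bicyclic enol ether, methyl (3aS,4S)-1-{[tert-butyl(dimethyl)silyl]oxy}-4-methyl-3,3a,4,5,6,7-hexahydro-2H-indene-4-carboxylate | CC(C)(C)[Si](C)(C)OC1CC[C@@H]2[C@@](C)(C(=O)OC)CCCC=12
F4 | step 3 | mirror-image sulfonium enolate (enantiomer of 9) | [O-]C1CC[C@@H]2[C@@](C)(C(=O)OC)CCCC=12.CN(C)[S+](N(C)C)N(C)C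
F5 | step 3 | mirror-image keto ester, methyl (3aS,4S,7aS)-4,7a-dimethyl-1-oxooctahydro-1H-indene-4-carboxylate | O=C1CC[C@@H]2[C@@](C)(C(=O)OC)CCC[C@@]21C
F6 | step 5 | methyl (3aR,4R,7aR)-1-[bis(phenylsulfanyl)methyl]-1-hydroxy-4,7a-dimethyloctahydro-1H-indene-4-carboxylate (C-1 epimers) | OC1(C(Sc3ccccc3)Sc3ccccc3)CC[C@H]2[C@](C)(C(=O)OC)CCC[C@]21C
F7 | step 5 | methyl (1R,4aR,8aS)-1,4a-dimethyl-6-oxo-5-(phenylsulfanyl)decahydronaphthalene-1-carboxylate (C-5 epimers) | O=C1CC[C@H]2[C@](C)(C(=O)OC)CCC[C@@]2(C)C1Sc3ccccc3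
F8 | step 9 | diol: 14 with CO2Me reduced to CH2OH and the C-8 ketone to CHOH (C-8 epimers) | OC1CC[C@H]2[C@](C)(CO)CCC[C@@]2(C)[C@@H]1CC=C
F9 | step 9 | hydroxy acetate: F8 with the primary hydroxyl acetylated | OC1CC[C@H]2[C@](C)(COC(C)=O)CCC[C@@]2(C)[C@@H]1CC=C
F10 | step 9 | [(1R,4aR,5S,8aR)-1,4a-dimethyl-6-oxo-5-(prop-2-en-1-yl)decahydronaphthalen-1-yl]methyl acetate | O=C1CC[C@H]2[C@](C)(COC(C)=O)CCC[C@@]2(C)[C@@H]1CC=C
F11 | step 9 | [(1R,4aR,5S,8aR)-1,4a-dimethyl-6-oxo-5-[(2E)-2-(2-oxooxolan-3-ylidene)ethyl]decahydronaphthalen-1-yl]methyl acetate | O=C1CC[C@H]2[C@](C)(COC(C)=O)CCC[C@@]2(C)[C@@H]1C/C=C3/C(=O)OCC3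
F12 | step 9 | [(1R,4aR,5S,8aR)-1,4a-dimethyl-6-oxo-5-[2-(2-oxo-2,5-dihydrofuran-3-yl)ethyl]decahydronaphthalen-1-yl]methyl acetate | O=C1CC[C@H]2[C@](C)(COC(C)=O)CCC[C@@]2(C)[C@@H]1CCC1=CCOC1=O
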